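The earlier runs and the new flask stem from a simulated flask from invented constants; noise was put on by code.

I follow the leftover, the pool cJa + cJb. The runs and the questions:

| flask | Ja | Jf | remark | time |
|---|---|---|---|---|
| noon | 0.24 M | 9.8 mM | run made earlier |  |
| dawn | 0.98 M | 9.8 mM | run made earlier |  |
| autumn | 0.49 M | 4.9 mM | run made earlier |  |
| eta | 0.49 M | 9.80 mM |  | 20 h |
| gamma | 0.49 M | 9.80 mM |  | 40 h |

| run | time / h | Jc / % | Jd / % | Ja / % | Jb / % |
|---|---|---|---|---|---|
| noon | 1.00 | 0 | 0 | 88 | 11 |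
| noon | 3.00 | 0 | 5 | 67 | 29 |
| noon | 6.00 | 3 | 7 | 49 | 41 |
| noon | 8.00 | 2 | 11 | 48 | 46 |
| noon | 12.0 | 0 | 15 | 36 | 46 |
| noon | 15.0 | 0 | 19 | 37 | 39 |
| noon | 20.0 | 2 | 27 | 29 | 42 |
| dawn | 3.00 | 0 | 2 | 68 | 30 |
| dawn | 6.00 | 0 | 6 | 52 | 39 |
| dawn | 8.00 | 0 | 12 | 46 | 44 |
| dawn | 12.0 | 2 | 17 | 34 | 44 |
| dawn | 15.0 | 0 | 22 | 32 | 40 |
| dawn | 20.0 | 0 | 34 | 35 | 34 |
| autumn | 2.00 | 2 | 2 | 76 | 20 |
| autumn | 5.00 | 2 | 4 | 57 | 37 |
| autumn | 10.0 | 0 | 11 | 43 | 44 |
| autumn | 15.0 | 0 | 22 | 34 | 40 |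
| autumn | 20.0 | 3 | 30 | 31 | 41 |

(scatter of a reading: 2 percentage points)

- which of these there is most of at the end, counted by the Ja in it, eta (Jb / Jd / Jc / Ja)
- which of these there is most of at the end, counted by the Ja in it, gamma (Jb / Jd / Jc / Ja)
- final amount of the leader among these, as a percentage of the Ja charged, in eta
- final amount of the leader among these, as a percentage of the Ja charged, in gamma

- a reading or a percentage of Jd counts all its forms, free or not

Noon and dawn carry the same Jf as eta and gamma and bracket their Ja charge, so I average those two runs. At 20.0 h they give Jb 38.0%, Ja 32.0% and Jd 30.5%, so I expect Jb to lead in eta.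

The bench rule for gamma says that twice the time gives twice the product, here 61.0% Jd. That rule needs a steady feed, but the pool, averaged over noon and dawn, reads 92.0% at 8.00 h and 70.0% at 20.0 h, a loss of a quarter.

I take a molecule in the pool to pass between Ja and Jb with a steady chance of leaving each hour. These readings give 0.0228 h⁻¹, the drain constant, the fraction of the pool lost per hour, which is a pool half-life of 30.4 h. By this reckoning the pool in gamma stands at 44.4% at 40 h, a further loss of 26 percentage points, less than the straight line's 30.5%. I therefore expect 55.6% in Jd and Jc together. Taking off Jc at its noon reading of 2% leaves 53.6% Jd, more than the whole pool, so I expect Jd to lead in gamma.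

The forecast says Jb at 39% for eta and Jd at 56% for gamma, reasoning that “Jd tracks the integral of Jb”. Its 56% is told of Jd, whereas my 55.6% is Jd and Jc together and my Jd is 53.6%.

The flask gives Jb at 38.1% in eta and Jd at 52.7% in gamma, with Jc at 3.53% and the pool at 43.7%.

    Ja ⇌ Jb (K = 1.50, k = 0.150 h⁻¹)
    Jb ⇌ Jd (K = 0.600, k = 0.0460 h⁻¹)
    Jf + Jc → Jg (k = 0.130 L mol⁻¹ h⁻¹)
    Jb ⇌ Jc (K = 3.00, k = 0.00270 h⁻¹)
    Je ⇌ Jd, rate k5*(cs5 - [Jd]) while solid is left; crystals form when [Jd] > cs5 (solubility = 7.40 mM, k = 0.670 h⁻¹)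

In gamma, by forward rates alone, Ja goes to Jb with a half-life of 4.6 h, shorter than the 15 h of Jb to Jd. Jb over Ja in gamma stands at 1.25 at 20.0 h and 1.28 at 40.0 h, the steady split my pool assumes, yet below the pre-equilibrium value 1.5.

For gamma read at 3.0 d, the drain constant gives a pool of 21.4%. The computed flask holds 22.2% there, with Jd at 72.7% and Jc at 4.78%.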